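**Strategy**

Atom labels: C1 is the benzylic CH2, C2 the acetoxy carbon, C8 the ketone carbon. The benzene ring bears one carbon substituent (C1), placed 1,3,5 to the two phenolic oxygens; this is the imprint of a 5-substituted cyclohexane-1,3-dione, so the arene is disconnected to dimethyl malonate and a methyl enone. One operation, conjugate addition then Claisen closure, forges two ring C–C bonds and the six-membered carbocycle with both oxygens already in place. The precursor is an acyclic (E)-heptadec-3-ene-2,12-dione whose C6 (future C2) is an (R)-configured triisopropylsilyl ether and whose far carbonyl is the spectator C8 ketone; C2 is set earlier by catalytic asymmetric allylation.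

Key step: step 7

Remarks on the chemistry:
- The target SMILES is read as the (R)-enantiomer at C2. The CIP order O > benzylic/allylic carbon > chain carbon holds in every intermediate, so the descriptor stays R from step 4 onwards.
- The C2 oxygen is carried as a triisopropylsilyl (TIPS) ether. It is chosen over smaller silyl groups because it has to survive methoxide at reflux, the acidic decarboxylation and the acidic aerobic dehydrogenation.
- Compound 14 is drawn as its triketo tautomer. It is expected to exist largely as an enol and as a mixture of ring diastereomers; both features disappear on aromatisation.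

**Route**

Step 1
Reactants: 1 cycloheptanone; 2 pentylmagnesium bromide
Product: 3 1-pentylcycloheptan-1-ol
Conditions: 2 (1.2 equiv), THF, 0 °C to rt; sat. aq. NH4Cl
Reagents that add atoms: none
Why: Grignard 1,2-addition of a primary alkylmagnesium halide to an unhindered cyclic ketone should give the tertiary alcohol, and no stereocentre is created.

Step 2
Reactants: 3 1-pentylcycloheptan-1-ol
Product: 4 1-pentylcyclohept-1-ene
Conditions: TsOH·H2O (5 mol %), toluene, reflux, Dean–Stark
Reagents that add atoms: none
Why: Acid-catalysed E1 dehydration of the tertiary alcohol under equilibrating conditions should favour the endocyclic trisubstituted alkene (Zaitsev elimination), and any exocyclic isomer is harmless because it would ozonolyse to volatile cycloheptanone and pentanal.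

Step 3
Reactants: 4 1-pentylcyclohept-1-ene
Product: 6 7-oxododecanal, via secondary ozonide 5 (not isolated)
Conditions: O3, CH2Cl2, −78 °C; then PPh3, −78 °C to rt
Reagents that add atoms: ozone, [O-][O+]=O
Why: Criegee ozonolysis of the ring alkene and reductive cleavage of the ozonide by PPh3 should open the ring to the 1,7-keto aldehyde without over-oxidation, and the product is kept neutral and used at once to avoid intramolecular aldol condensation.

Step 4
Reactants: 6 7-oxododecanal; 7 allyltributylstannane
Product: 8 (12R)-12-hydroxypentadec-14-en-6-one
Conditions: 7 (1.3 equiv), (S)-BINOL (10 mol %), Ti(OiPr)4 (10 mol %), 4 Å molecular sieves, CH2Cl2, −20 °C; sat. aq. NaHCO3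
Reagents that add atoms: none
Why: Keck asymmetric allylation, in which the (S)-BINOL/Ti(OiPr)4 Lewis acid activates only the aldehyde (the stannane is too weak a nucleophile for the dialkyl ketone) and is expected to deliver the allyl group to the Si face of the unbranched aldehyde, setting the carbinol carbon (future C2) as R.

Step 5
Reactants: 8 (12R)-12-hydroxypentadec-14-en-6-one
Product: 9 (12R)-12-{[tri(propan-2-yl)silyl]oxy}pentadec-14-en-6-one
Conditions: TIPSOTf (1.15 equiv), 2,6-lutidine (2 equiv), CH2Cl2, −78 to 0 °C
Reagents that add atoms: triisopropylsilyl trifluoromethanesulfonate (TIPSOTf), CC(C)[Si](C(C)C)(C(C)C)OS(=O)(=O)C(F)(F)F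
Why: O-silylation of the secondary alcohol by a silyl triflate with a weak hindered base is fast at low temperature whereas the dialkyl ketone is not enolised, and the configuration is retained because only the O–H bond reacts.

Step 6
Reactants: 9 (12R)-12-{[tri(propan-2-yl)silyl]oxy}pentadec-14-en-6-one; 10 methyl vinyl ketone (but-3-en-2-one)
Product: 11 (3E,6R)-6-{[tri(propan-2-yl)silyl]oxy}heptadec-3-ene-2,12-dione
Conditions: 10 (4 equiv), second-generation Grubbs catalyst (3 mol %), CH2Cl2, 40 °C
Reagents that add atoms: none
Why: Olefin cross-metathesis of the terminal alkene with an excess of an electron-poor enone that homodimerises slowly should give the conjugated E-enone under thermodynamic control, and the ketone and silyl ether are inert to the ruthenium carbene.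

Step 7
Reactants: 11 (3E,6R)-6-{[tri(propan-2-yl)silyl]oxy}heptadec-3-ene-2,12-dione; 12 dimethyl malonate
Product: 14 methyl 2,4-dioxo-6-[(2R)-8-oxo-2-{[tri(propan-2-yl)silyl]oxy}tridecyl]cyclohexane-1-carboxylate, via open-chain Michael adduct 13 (not isolated)
Conditions: 12 (1.3 equiv), NaOMe (1.2 equiv), MeOH, 0 °C then reflux; 1 M HCl to pH 3, 0 °C
Reagents that add atoms: none
Why: Sodium dimethyl malonate adds to the enone β-carbon (Michael addition) to give adduct 13, proton transfer generates the methyl-ketone enolate, and this enolate acylates on one malonate ester with loss of methoxide (Claisen condensation), after which the acidic cyclic tricarbonyl product is deprotonated irreversibly and pulls the whole sequence forward. The closest known reaction type is the classical enone plus malonate synthesis of 5-substituted cyclohexane-1,3-diones, as used for dimedone and for 5-alkylresorcinols. The one ring formed, the six-membered carbocycle, closes in a 6-exo-trig mode, the enolate carbon attacking an ester carbonyl whose C=O lies outside the new ring. No lasting stereocentre is created: the two ring CH centres form as an equilibrating mixture and are erased by decarboxylation and aromatisation, while the non-enolisable (R)-carbinol centre is untouched. The step needs conjugate addition to outpace γ-deprotonation of the enone and loss of silanolate, which is secured by keeping malonate in slight excess over NaOMe so that the only base present is the weakly basic malonate anion and by running the addition stage cold before heating; ring closure can only go through the methyl-side enolate because the other enolate would give a four-membered ring. The distant C8 ketone is several pKa units less acidic than malonate and has no favourable ring size for closure, and the bulky triisopropylsilyl group withholds the C2 alkoxide that could otherwise lactonise onto the ester.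

Step 8
Reactants: 14 methyl 2,4-dioxo-6-[(2R)-8-oxo-2-{[tri(propan-2-yl)silyl]oxy}tridecyl]cyclohexane-1-carboxylate
Product: 16 5-[(2R)-8-oxo-2-{[tri(propan-2-yl)silyl]oxy}tridecyl]cyclohexane-1,3-dione, via β-keto acid 15 (not isolated)
Conditions: 2 M aq. NaOH, MeOH, 65 °C; then 2 M HCl to pH 3, 50 °C
Reagents that add atoms: none
Why: Saponification of the ester, with the ring protected from retro-Claisen cleavage as its enolate, followed by decarboxylation of the β-keto acid on acidification should leave a dione whose substituted ring carbon is no longer stereogenic; the TIPS ether and the distal ketone tolerate both stages.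

Step 9
Reactants: 16 5-[(2R)-8-oxo-2-{[tri(propan-2-yl)silyl]oxy}tridecyl]cyclohexane-1,3-dione
Product: 17 (12R)-13-(3,5-dihydroxyphenyl)-12-{[tri(propan-2-yl)silyl]oxy}tridecan-6-one
Conditions: Pd(O2CCF3)2 (5 mol %), 2-(dimethylamino)pyridine (10 mol %), TsOH·H2O (20 mol %), O2 (1 atm), DMSO, 80 °C
Reagents that add atoms: none
Why: Aerobic dehydrogenation catalysed by divalent palladium, in which the enolised dione (a 3-hydroxycyclohex-2-enone) forms a Pd enolate at a ring CH2, β-hydride elimination from the substituted ring carbon gives a hydroxy dienone that tautomerises irreversibly to the resorcinol, and O2 reoxidises the Pd hydride; the acyclic ketone reacts far more slowly and the silyl ether shields the carbinol from alcohol oxidation.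

Step 10
Reactants: 17 (12R)-13-(3,5-dihydroxyphenyl)-12-{[tri(propan-2-yl)silyl]oxy}tridecan-6-one
Product: 19 5-[(2R)-2-(acetyloxy)-8-oxotridecyl]-1,3-phenylene diacetate, via free triol 18 (not isolated)
Conditions: TBAF (3 equiv), THF, rt to 40 °C; then Ac2O (8 equiv), pyridine, DMAP (10 mol %), 0 °C to rt
Reagents that add atoms: acetic anhydride, CC(=O)OC(C)=O
Why: Fluoride cleaves the Si–O bond (desilylation) without touching the C2–O bond, so the configuration is retained, and DMAP-catalysed acetylation of both phenols and the secondary alcohol in the same flask avoids isolating the polar triol.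

Step 11
Reactants: 19 5-[(2R)-2-(acetyloxy)-8-oxotridecyl]-1,3-phenylene diacetate
Product: 20 (2R)-1-(3,5-dihydroxyphenyl)-8-oxotridecan-2-yl acetate
Conditions: NH4OAc, MeOH–H2O (4:1), rt
Reagents that add atoms: none
Why: Aryl acetates, which have a phenoxide leaving group, undergo NH4OAc-mediated solvolysis at room temperature far faster than a secondary alkyl acetate (chemoselective deacetylation), so both phenols should be released while the C2 acetate and its configuration stay untouched.

**Compound list**

1 | cycloheptanone | O=C1CCCCCC1 | starting material
2 | pentylmagnesium bromide | CCCCC[Mg]Br | starting material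
3 | 1-pentylcycloheptan-1-ol | CCCCCC1(O)CCCCCC1 | intermediate
4 | 1-pentylcyclohept-1-ene | CCCCCC1=CCCCCC1 | intermediate
5 | 1-pentyl-8,9,10-trioxabicyclo[5.2.1]decane (secondary ozonide, not isolated) | CCCCCC12CCCCCC(O1)OO2 | intermediate
6 | 7-oxododecanal | CCCCCC(=O)CCCCCC=O | intermediate
7 | allyltributylstannane (tributyl(prop-2-en-1-yl)stannane) | C=CC[Sn](CCCC)(CCCC)CCCC | starting material
8 | (12R)-12-hydroxypentadec-14-en-6-one | C=CC[C@H](O)CCCCCC(=O)CCCCC | intermediate
9 | (12R)-12-{[tri(propan-2-yl)silyl]oxy}pentadec-14-en-6-one | C=CC[C@H](O[Si](C(C)C)(C(C)C)C(C)C)CCCCCC(=O)CCCCC | intermediate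
10 | methyl vinyl ketone (but-3-en-2-one) | CC(=O)C=C | starting material
11 | (3E,6R)-6-{[tri(propan-2-yl)silyl]oxy}heptadec-3-ene-2,12-dione | CC(=O)/C=C/C[C@H](O[Si](C(C)C)(C(C)C)C(C)C)CCCCCC(=O)CCCCC | intermediate
12 | dimethyl malonate | COC(=O)CC(=O)OC | starting material
13 | dimethyl 2-[(6R)-2,12-dioxo-6-{[tri(propan-2-yl)silyl]oxy}heptadecan-4-yl]propanedioate (Michael adduct, both C4 epimers, not isolated) | COC(=O)C(C(=O)OC)C(CC(C)=O)C[C@H](O[Si](C(C)C)(C(C)C)C(C)C)CCCCCC(=O)CCCCC | intermediate
14 | methyl 2,4-dioxo-6-[(2R)-8-oxo-2-{[tri(propan-2-yl)silyl]oxy}tridecyl]cyclohexane-1-carboxylate (ring diastereomers, enol tautomers) | COC(=O)C1C(=O)CC(=O)CC1C[C@H](O[Si](C(C)C)(C(C)C)C(C)C)CCCCCC(=O)CCCCC | intermediate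
15 | 2,4-dioxo-6-[(2R)-8-oxo-2-{[tri(propan-2-yl)silyl]oxy}tridecyl]cyclohexane-1-carboxylic acid (not isolated) | OC(=O)C1C(=O)CC(=O)CC1C[C@H](O[Si](C(C)C)(C(C)C)C(C)C)CCCCCC(=O)CCCCC | intermediate
16 | 5-[(2R)-8-oxo-2-{[tri(propan-2-yl)silyl]oxy}tridecyl]cyclohexane-1,3-dione | O=C1CC(=O)CC(C1)C[C@H](O[Si](C(C)C)(C(C)C)C(C)C)CCCCCC(=O)CCCCC | intermediate
17 | (12R)-13-(3,5-dihydroxyphenyl)-12-{[tri(propan-2-yl)silyl]oxy}tridecan-6-one | CCCCCC(=O)CCCCC[C@H](Cc1cc(O)cc(O)c1)O[Si](C(C)C)(C(C)C)C(C)C | intermediate
18 | (12R)-13-(3,5-dihydroxyphenyl)-12-hydroxytridecan-6-one (not isolated) | CCCCCC(=O)CCCCC[C@H](Cc1cc(O)cc(O)c1)O | intermediate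
19 | 5-[(2R)-2-(acetyloxy)-8-oxotridecyl]-1,3-phenylene diacetate | CCCCCC(=O)CCCCC[C@H](Cc1cc(OC(C)=O)cc(OC(C)=O)c1)OC(C)=O | intermediate
20 | (2R)-1-(3,5-dihydroxyphenyl)-8-oxotridecan-2-yl acetate | CCCCCC(=O)CCCCC[C@H](Cc1cc(O)cc(O)c1)OC(C)=O | target

**Step count**

Total step count: 11. Longest linear sequence: 11 steps, from cycloheptanone 1 to target 20.

**Steps most likely to fail**

1. Step 7 (annulation). Before the malonate has added, the enone may be deprotonated at its γ-carbon and expel the silyloxy group, or the sequence may stall at the open-chain adduct and revert. The fallback sets out from alkene 9 and returns at keto ester 14. Cross-metathesis of 9 with methyl acrylate under the conditions of step 6 would give methyl (2E,5R)-11-oxo-5-{[tri(propan-2-yl)silyl]oxy}hexadec-2-enoate F1, a less acidic acceptor. Michael addition of methyl acetoacetate (NaOMe, MeOH, reflux) to F1, followed by Claisen closure of the acetoacetate methyl-ketone enolate onto the chain ester, is the other classical entry to this ring system and would give 14 directly, with the ester in the same position.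

2. Step 9 (aromatisation). The dehydrogenation may stall, the catalyst may precipitate as palladium metal, or the acid co-catalyst may strip the silyl group, after which the freed carbinol would be oxidised. The fallback sets out from keto ester 14, returns at resorcinol 17 and replaces steps 8 and 9. The ring is aromatised before the ester is removed: bromination of the enolised tricarbonyl with Br2 (1 equiv) in DMF at 0 °C and dehydrobromination on warming should give methyl 2,4-dihydroxy-6-[(2R)-8-oxo-2-{[tri(propan-2-yl)silyl]oxy}tridecyl]benzoate F2. Saponification of F2 with hot aq. NaOH and decarboxylation of the resulting β-resorcylic acid on acidification would then give 17.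

3. Step 4 (allylation). Aldehyde-over-ketone selectivity may erode, the 1,7-keto aldehyde may be consumed by Lewis-acid-promoted intramolecular aldol condensation during the long reaction time, or facial selectivity may be insufficient. The fallback sets out from pentylmagnesium bromide 2, which is now used last, together with commercial cycloheptene, and returns at silyl ether 9, so that no ketone is present when the stereocentre is made. Ozonolysis of cycloheptene in CH2Cl2/MeOH with NaHCO3, then Ac2O/Et3N, would give methyl 7-oxoheptanoate F3. Allylation as in step 4, or with the Si-face-selective (−)-B-allyldiisopinocampheylborane at −78 °C (which an ester tolerates), would give methyl (7R)-7-hydroxydec-9-enoate F4. Silylation with TIPSOTf/2,6-lutidine would give methyl (7R)-7-{[tri(propan-2-yl)silyl]oxy}dec-9-enoate F5. Treatment with Me(MeO)NH·HCl/iPrMgCl would give (7R)-N-methoxy-N-methyl-7-{[tri(propan-2-yl)silyl]oxy}dec-9-enamide F6, and addition of 2 to this Weinreb amide would give ketone 9.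

**Further compounds**

F1 | step 7 | methyl (2E,5R)-11-oxo-5-{[tri(propan-2-yl)silyl]oxy}hexadec-2-enoate | COC(=O)/C=C/C[C@H](O[Si](C(C)C)(C(C)C)C(C)C)CCCCCC(=O)CCCCC
F2 | step 9 | methyl 2,4-dihydroxy-6-[(2R)-8-oxo-2-{[tri(propan-2-yl)silyl]oxy}tridecyl]benzoate | COC(=O)c1c(O)cc(O)cc1C[C@H](O[Si](C(C)C)(C(C)C)C(C)C)CCCCCC(=O)CCCCC
F3 | step 4 | methyl 7-oxoheptanoate | COC(=O)CCCCCC=O
F4 | step 4 | methyl (7R)-7-hydroxydec-9-enoate | C=CC[C@H](O)CCCCCC(=O)OC
F5 | step 4 | methyl (7R)-7-{[tri(propan-2-yl)silyl]oxy}dec-9-enoate | C=CC[C@H](O[Si](C(C)C)(C(C)C)C(C)C)CCCCCC(=O)OC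
F6 | step 4 | (7R)-N-methoxy-N-methyl-7-{[tri(propan-2-yl)silyl]oxy}dec-9-enamide | C=CC[C@H](O[Si](C(C)C)(C(C)C)C(C)C)CCCCCC(=O)N(C)OC
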